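**Plan**

Retrosynthesis: the acid is released from its methyl ester; the Cc=CMe2 alkene is cut (Wittig), then the C6–prenyl bond (dearomative C-alkylation of ring A), then the Ca–Cb bond together with a temporary O5–Cc lactol bond (ortho-quinone methide plus enamine), then C6–Ca (sulfonylmethylation), the arm C–phenyl bond (conjugate addition to a coumarin), the pyranone ring that carries the arm, the C8–CHO bond and last ring B (O1–C2 oxa-Michael, C4a–C4 acylation).
Forward: ring B is closed first on 3,5-dimethoxyphenol, the δ-lactone ring that holds the acid arm and blocks O7 second, the temporary lactol ring on O5 third; ring A is then dearomatised at C6, the acetal ring is opened and the aldehyde is olefinated.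
Feature used: at C6, the future quaternary carbon of ring A, the long side chain begins with a methylene (Ca) whose neighbour Cb is stereogenic and carries the vinylic CH (Cc); while ring A is still a phenol, Ca can be the exocyclic methylene of an ortho-quinone methide and Cc an aldehyde carbon with Cb as its α-carbon.
Stereochemistry: C2/C3 come from a quinine-catalysed oxa-Michael closure and C3 equilibration, the arm carbon from Rh/(R)-Segphos phenyl addition, Cb from the (S)-diarylprolinol silyl ether, and C6 from Cb through the O5-fused acetal ring, in which prenyl enters trans to the pseudo-equatorial side chain.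
The acetal ring has to be fused through O5, the oxygen next to the acyl-bearing carbon C4a; a ring through O7 would relay Cb to the C6 epimer, so O7 stays inside the arm lactone until the O5 ring is fixed as a silyl acetal.

Key step: step 10

Remark: the target is treated as the drawn tautomer of an enolised β-triketone (C4 enol, C5 and C7 keto), its other tautomers being the same compound; locants are those of the chromanone core (O1, C2, C3, C4, C4a, C5–C8, C8a), and Ca, Cb, Cc are the first three carbons of the long chain on C6.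

**Route**

Step 1
Reactants: 1 3,5-dimethoxyphenol; 2 tigloyl chloride [(E)-2-methylbut-2-enoyl chloride]
Product: 3 (E)-1-(2-hydroxy-4,6-dimethoxyphenyl)-2-methylbut-2-en-1-one
Conditions: AlCl3 (1.5 equiv), CH2Cl2, 0 °C → rt; dilute HCl work-up
Reagents that add atoms: none
Why: Friedel–Crafts acylation of an activated phenol places the acyl group ortho to the hydroxyl, where the ketone is held as an aluminium chelate; the chelated phenol does not add to the enone, so the open aryl tigloyl ketone is kept for the asymmetric ring closure.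

Step 2
Reactants: 3 (E)-1-(2-hydroxy-4,6-dimethoxyphenyl)-2-methylbut-2-en-1-one
Product: 5 (2R,3R)-5,7-dimethoxy-2,3-dimethylchroman-4-one, via cis-chromanone 4 (not isolated)
Conditions: (−)-quinine (20 mol %), PhCl, 10 °C; then p-TsOH·H2O (40 mol %), 40 °C
Reagents that add atoms: none
Why: Cinchona-alkaloid-catalysed intramolecular oxa-Michael addition of an ortho-tigloylphenol (6-endo-trig), in which the quinuclidine nitrogen and the C9 hydroxyl of quinine hold phenoxide and enone so that O1 bonds to one face of C2 and should give 2R, after which acid-catalysed enolisation turns the kinetic C3 epimer into the more stable trans isomer without touching C2.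

Step 3
Reactants: 5 (2R,3R)-5,7-dimethoxy-2,3-dimethylchroman-4-one
Product: 6 (2R,3R)-5,7-dimethoxy-2,3-dimethyl-4-oxochromane-8-carbaldehyde
Conditions: Cl2CHOMe, TiCl4, CH2Cl2, −78 → 0 °C; then H2O
Reagents that add atoms: dichloromethyl methyl ether, COC(Cl)Cl; water, O
Why: Rieche formylation (electrophilic aromatic substitution) should take C8, which lies between one methoxy group and the tied-back ring oxygen and para to the 5-methoxy group, in preference to C6, which is flanked by two methoxy groups, one of them pressed towards it by the peri carbonyl.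

Step 4
Reactants: 6 (2R,3R)-5,7-dimethoxy-2,3-dimethyl-4-oxochromane-8-carbaldehyde
Product: 7 (2R,3R)-5,7-dihydroxy-2,3-dimethyl-4-oxochromane-8-carbaldehyde
Conditions: BCl3 (3 equiv), CH2Cl2, −78 → 0 °C; then H2O
Reagents that add atoms: none
Why: Chelation-assisted ether cleavage: BCl3 removes methyl groups from methoxy groups that sit ortho to a carbonyl, here the 5-OMe (C4 ketone) and the 7-OMe (aldehyde), and leaves the ring-B ether and both stereocentres alone.

Step 5
Reactants: 7 (2R,3R)-5,7-dihydroxy-2,3-dimethyl-4-oxochromane-8-carbaldehyde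
Product: 9 (2R,3R)-5-hydroxy-2,3-dimethyl-2,3-dihydro-4H,8H-pyrano[2,3-f]chromene-4,8-dione (coumarin ring fused at O7/C8), via ester ylide 8 (not isolated)
Conditions: Ph3P=C=C=O (1.1 equiv), toluene, 110 °C
Reagents that add atoms: (triphenylphosphoranylidene)ketene, O=C=C=P(c1ccccc1)(c1ccccc1)c1ccccc1
Why: The cumulated ylide is acylated by the more acidic 7-OH and the resulting ester ylide closes the pyranone by intramolecular Wittig reaction with the neighbouring aldehyde (coumarin synthesis, Z alkene enforced by the ring), while the 5-OH, hydrogen-bonded to the ketone, stays free.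

Step 6
Reactants: 9 (2R,3R)-5-hydroxy-2,3-dimethyl-2,3-dihydro-4H,8H-pyrano[2,3-f]chromene-4,8-dione
Product: 10 (2R,3R,10R)-5-hydroxy-2,3-dimethyl-10-phenyl-2,3,9,10-tetrahydro-4H,8H-pyrano[2,3-f]chromene-4,8-dione
Conditions: PhB(OH)2 (5 equiv), Rh(acac)(C2H4)2 (3 mol %), (R)-Segphos (3.3 mol %), dioxane/H2O (10:1), 60 °C
Reagents that add atoms: phenylboronic acid, OB(O)c1ccccc1
Why: Hayashi–Miyaura rhodium-catalysed asymmetric 1,4-addition of an arylboronic acid to a coumarin, in which the (R)-Segphos complex delivers phenyl to one face of C10 and should give the 10R lactone, the sense established for coumarins, the remote C2/C3 centres having no say.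

Step 7
Reactants: 10 (2R,3R,10R)-5-hydroxy-2,3-dimethyl-10-phenyl-2,3,9,10-tetrahydro-4H,8H-pyrano[2,3-f]chromene-4,8-dione
Product: 11 (2R,3R,10R)-5-hydroxy-2,3-dimethyl-6-[(4-methylphenyl)sulfonylmethyl]-10-phenyl-2,3,9,10-tetrahydro-4H,8H-pyrano[2,3-f]chromene-4,8-dione
Conditions: (CH2O)n, TolSO2Na, HCO2H/H2O (4:1), 50 °C
Reagents that add atoms: formaldehyde (as paraformaldehyde), C=O; sodium p-toluenesulfinate, Cc1ccc(cc1)S(=O)[O-].[Na+]
Why: Three-component sulfonylmethylation of a phenol (hydroxymethylation, then capture of the benzylic cation at sulfur by the sulfinate) at C6, the only unsubstituted ring position, which is ortho to O5 and para to O1.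

Step 8
Reactants: 12 ethyl 5-oxohexanoate
Product: 13 ethyl 5-methylhex-5-enoate
Conditions: Ph3PCH3Br, KOtBu, THF, 0 °C → rt
Reagents that add atoms: methylenetriphenylphosphorane (made from methyltriphenylphosphonium bromide), C=P(c1ccccc1)(c1ccccc1)c1ccccc1
Why: Wittig methylenation of the ketone, which the ester survives because non-stabilised ylides react far faster with ketones than with esters.

Step 9
Reactants: 13 ethyl 5-methylhex-5-enoate
Product: 14 5-methylhex-5-enal
Conditions: i-Bu2AlH (1.05 equiv), CH2Cl2, −78 °C; aq. potassium sodium tartrate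
Reagents that add atoms: none
Why: Partial ester reduction: at −78 °C the aluminium hemiacetal is stable and gives the aldehyde only on work-up.

Step 10
Reactants: 11 (2R,3R,10R)-5-hydroxy-2,3-dimethyl-6-[(4-methylphenyl)sulfonylmethyl]-10-phenyl-2,3,9,10-tetrahydro-4H,8H-pyrano[2,3-f]chromene-4,8-dione; 14 5-methylhex-5-enal
Product: 16 O5-lactol of (2R)-2-{[(2R,3R,10R)-5-hydroxy-2,3-dimethyl-4,8-dioxo-10-phenyl-2,3,9,10-tetrahydro-4H,8H-pyrano[2,3-f]chromen-6-yl]methyl}-5-methylhex-5-enal (2-hydroxychroman ring closed on O5; anomeric mixture), via ortho-quinone methide 15 (not isolated)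
Conditions: (S)-2-[diphenyl(trimethylsilyloxy)methyl]pyrrolidine (20 mol %), K2CO3 (1.5 equiv), H2O (3 equiv), CH2Cl2, 0 °C → rt; NaH2PO4/Na2HPO4 buffer (pH 6) work-up
Reagents that add atoms: none
Why: K2CO3 deprotonates O5–H, the only free phenol of 11, and the phenoxide expels p-toluenesulfinate to give the ortho-quinone methide 15 (C5=O, C6=Ca), while 14 and the amine form the E-enamine. The enamine α-carbon (Cb) adds to Ca, ring A becomes aromatic again, the O5 phenoxide closes on the iminium carbon Cc (6-exo-trig), and water releases the catalyst and lactol 16, which is in ring–chain equilibrium with its hydroxy aldehyde form. The closest known reaction is the enamine-catalysed α-alkylation of aldehydes by ortho-quinone methides released from 2-(sulfonylmethyl)phenols, a formal [4+2] annulation that ends in chroman-2-ols. Cb is set by the diphenyl(silyloxy)methyl group of the (S)-catalyst, which covers one face of the anti E-enamine so that Ca bonds to the open face and should give R; the anomeric carbon is left as a mixture because it ends as an alkene carbon. The step needs conjugate attack at Ca in preference to the ketone and lactone carbonyls, which the gain of aromaticity secures, and it needs the lactol on O5 and not on O7, which the lactone on O7 secures. Only the O5-fused ring relays Cb to the required face of C6 in step 12.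

Step 11
Reactants: 16 O5-lactol (ring–chain tautomer of the hydroxy aldehyde)
Product: 17 tert-butyldimethylsilyl ether of lactol 16 (2-silyloxychroman acetal on O5; anomeric mixture)
Conditions: t-BuMe2SiCl, imidazole, DMF, 0 °C → rt
Reagents that add atoms: tert-butyldimethylsilyl chloride, CC(C)(C)[Si](C)(C)Cl
Why: Anomeric O-silylation: the hemiacetal hydroxyl is silylated readily whereas the C5 phenol of the open tautomer is hydrogen-bonded to the C4 ketone and flanked on both sides, so the ring–chain equilibrium should drain into the closed silyl acetal, which is stable to the methoxide of the next step.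

Step 12
Reactants: 17 tert-butyldimethylsilyl ether of lactol 16
Product: 19 (6S)-6-prenyl cyclohexa-2,4-dienone (ring A dearomatised: C7 ketone; C8=C8a and C4a=C5 double bonds; C6 bearing prenyl and Ca; O5 silyl acetal ring and ring B intact; arm as methyl ester), via sodium phenoxide 18 (not isolated)
Conditions: NaOMe (1.05 equiv), MeOH, 0 °C; then prenyl bromide (1.5 equiv), −10 °C → rt
Reagents that add atoms: sodium methoxide, C[O-].[Na+]; prenyl bromide, CC(C)=CCBr
Why: Methoxide opens the aryl lactone to the methyl ester and the O7 phenoxide, which is C-alkylated in the protic medium used for alkylative dearomatisation of acylphloroglucinols; C6 should be preferred over C8, which carries the bulky benzylic arm, and the new bond should form trans to the pseudo-equatorial 3-methylbut-3-enyl group of the O5-fused half-chair, on the face from which the acetal ring passes directly into a chair with prenyl axial beside the axial hydrogen of Cb, which sets C6 as in the target.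

Step 13
Reactants: 19 (6S)-6-prenyl cyclohexa-2,4-dienone
Product: 20 methyl (3R)-3-[(2R,3R,6R)-6-[(2R)-2-formyl-5-methylhex-5-en-1-yl]-4-hydroxy-2,3-dimethyl-6-(3-methylbut-2-en-1-yl)-5,7-dioxo-3,5,6,7-tetrahydro-2H-chromen-8-yl]-3-phenylpropanoate (C6 arranged in space as in 19; the descriptor changes with the CIP order)
Conditions: Bu4NF/AcOH (1:1), THF, 0 °C
Reagents that add atoms: none
Why: Fluoride removes the silyl group and the freed hemiacetal, now attached to a vinylogous acid oxygen, collapses to the aldehyde and the enolised β-triketone, while acetic acid keeps the medium from epimerising Cb.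

Step 14
Reactants: 20 aldehyde methyl ester
Product: 21 methyl (3R)-3-[(2R,3R,6S)-4-hydroxy-2,3-dimethyl-6-(3-methylbut-2-en-1-yl)-6-[(2R)-5-methyl-2-(2-methylprop-1-en-1-yl)hex-5-en-1-yl]-5,7-dioxo-3,5,6,7-tetrahydro-2H-chromen-8-yl]-3-phenylpropanoate
Conditions: i-PrPPh3I, n-BuLi, THF, −78 → 0 °C (3.5 equiv of ylide)
Reagents that add atoms: isopropylidenetriphenylphosphorane (made from isopropyltriphenylphosphonium iodide), CC(C)=P(c1ccccc1)(c1ccccc1)c1ccccc1
Why: Wittig olefination with a non-stabilised ylide: the first equivalent deprotonates the triketone enol, whose delocalised enolate shields the ring carbonyls, and the aldehyde should react at low temperature faster than it enolises, so Cb is kept.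

Step 15
Reactants: 21 methyl ester of the target
Product: 22 (3R)-3-[(2R,3R,6S)-4-hydroxy-2,3-dimethyl-6-(3-methylbut-2-en-1-yl)-6-[(2R)-5-methyl-2-(2-methylprop-1-en-1-yl)hex-5-en-1-yl]-5,7-dioxo-3,5,6,7-tetrahydro-2H-chromen-8-yl]-3-phenylpropanoic acid (target)
Conditions: LiOH, THF/MeOH/H2O, rt; then dilute HCl to pH 4
Reagents that add atoms: lithium hydroxide, [Li+].[OH-]
Why: Saponification of the methyl ester: the ring system is present as its enolate and is not attacked, and mild acidification avoids acid-induced cyclisation of the prenyl groups onto the enol oxygens.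

**Compound list**

1 | 3,5-dimethoxyphenol | COc1cc(O)cc(OC)c1 | starting material
2 | tigloyl chloride, (E)-2-methylbut-2-enoyl chloride | C/C=C(\C)C(=O)Cl | starting material
3 | (E)-1-(2-hydroxy-4,6-dimethoxyphenyl)-2-methylbut-2-en-1-one | C/C=C(\C)C(=O)c1c(O)cc(OC)cc1OC | intermediate
4 | (2R,3S)-5,7-dimethoxy-2,3-dimethylchroman-4-one (cis; kinetic C3 epimer; not isolated) | COc1cc(OC)c2C(=O)[C@@H](C)[C@@H](C)Oc2c1 | intermediate
5 | (2R,3R)-5,7-dimethoxy-2,3-dimethylchroman-4-one (trans) | COc1cc(OC)c2C(=O)[C@H](C)[C@@H](C)Oc2c1 | intermediate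
6 | (2R,3R)-5,7-dimethoxy-2,3-dimethyl-4-oxochromane-8-carbaldehyde | COc1cc(OC)c2C(=O)[C@H](C)[C@@H](C)Oc2c1C=O | intermediate
7 | (2R,3R)-5,7-dihydroxy-2,3-dimethyl-4-oxochromane-8-carbaldehyde | Oc1cc(O)c2C(=O)[C@H](C)[C@@H](C)Oc2c1C=O | intermediate
8 | 7-O-[(triphenylphosphoranylidene)acetyl] ester of 7 (ester ylide; not isolated) | O=C(C=P(c1ccccc1)(c1ccccc1)c1ccccc1)Oc1cc(O)c2C(=O)[C@H](C)[C@@H](C)Oc2c1C=O | intermediate
9 | (2R,3R)-5-hydroxy-2,3-dimethyl-2,3-dihydro-4H,8H-pyrano[2,3-f]chromene-4,8-dione | O=C1C=Cc2c(O1)cc(O)c1C(=O)[C@H](C)[C@@H](C)Oc21 | intermediate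
10 | (2R,3R,10R)-5-hydroxy-2,3-dimethyl-10-phenyl-2,3,9,10-tetrahydro-4H,8H-pyrano[2,3-f]chromene-4,8-dione | O=C1C[C@H](c3ccccc3)c2c(O1)cc(O)c1C(=O)[C@H](C)[C@@H](C)Oc21 | intermediate
11 | (2R,3R,10R)-5-hydroxy-2,3-dimethyl-6-[(4-methylphenyl)sulfonylmethyl]-10-phenyl-2,3,9,10-tetrahydro-4H,8H-pyrano[2,3-f]chromene-4,8-dione | Cc1ccc(cc1)S(=O)(=O)Cc1c(O)c2C(=O)[C@H](C)[C@@H](C)Oc2c2c1OC(=O)C[C@@H]2c1ccccc1 | intermediate
12 | ethyl 5-oxohexanoate | CCOC(=O)CCCC(C)=O | starting material
13 | ethyl 5-methylhex-5-enoate | CCOC(=O)CCCC(C)=C | intermediate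
14 | 5-methylhex-5-enal | C=C(C)CCCC=O | intermediate
15 | ortho-quinone methide of 11 (C5=O, C6=CH2, C7=C8, C8a=C4a; lactone and ring B unchanged; not isolated) | C=C1C(=O)C2C(=O)[C@H](C)[C@@H](C)OC=2C2=C1OC(=O)C[C@@H]2c1ccccc1 | intermediate
16 | O5-lactol of (2R)-2-{[(2R,3R,10R)-5-hydroxy-2,3-dimethyl-4,8-dioxo-10-phenyl-2,3,9,10-tetrahydro-4H,8H-pyrano[2,3-f]chromen-6-yl]methyl}-5-methylhex-5-enal (ring O5–Cc–Cb–Ca–C6–C5; Cb R; anomeric carbon undefined) | C=C(C)CC[C@@H]4Cc1c(OC4O)c2C(=O)[C@H](C)[C@@H](C)Oc2c2c1OC(=O)C[C@@H]2c1ccccc1 | intermediate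
17 | tert-butyldimethylsilyl ether of lactol 16 (anomeric carbon undefined) | C=C(C)CC[C@@H]4Cc1c(OC4O[Si](C)(C)C(C)(C)C)c2C(=O)[C@H](C)[C@@H](C)Oc2c2c1OC(=O)C[C@@H]2c1ccccc1 | intermediate
18 | sodium 7-phenoxide of the methyl ester formed by methanolysis of the lactone of 17 (not isolated) | C=C(C)CC[C@@H]4Cc1c(OC4O[Si](C)(C)C(C)(C)C)c2C(=O)[C@H](C)[C@@H](C)Oc2c([C@H](CC(=O)OC)c2ccccc2)c1[O-].[Na+] | intermediate
19 | (6S)-6-prenyl cyclohexa-2,4-dienone: C7 ketone, C8=C8a and C4a=C5 double bonds, C6 bearing prenyl and Ca, O5 silyl acetal ring and ring B intact, (R)-arm as methyl ester | C=C(C)CC[C@@H]4C[C@@]1(CC=C(C)C)C(OC4O[Si](C)(C)C(C)(C)C)=C2C(=O)[C@H](C)[C@@H](C)OC2=C([C@H](CC(=O)OC)c2ccccc2)C1=O | intermediate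
20 | methyl (3R)-3-[(2R,3R,6R)-6-[(2R)-2-formyl-5-methylhex-5-en-1-yl]-4-hydroxy-2,3-dimethyl-6-(3-methylbut-2-en-1-yl)-5,7-dioxo-3,5,6,7-tetrahydro-2H-chromen-8-yl]-3-phenylpropanoate | C=C(C)CC[C@@H](C=O)C[C@@]1(CC=C(C)C)C(=O)C2=C(O)[C@H](C)[C@@H](C)OC2=C([C@H](CC(=O)OC)c2ccccc2)C1=O | intermediate
21 | methyl (3R)-3-[(2R,3R,6S)-4-hydroxy-2,3-dimethyl-6-(3-methylbut-2-en-1-yl)-6-[(2R)-5-methyl-2-(2-methylprop-1-en-1-yl)hex-5-en-1-yl]-5,7-dioxo-3,5,6,7-tetrahydro-2H-chromen-8-yl]-3-phenylpropanoate | C=C(C)CC[C@@H](C=C(C)C)C[C@@]1(CC=C(C)C)C(=O)C2=C(O)[C@H](C)[C@@H](C)OC2=C([C@H](CC(=O)OC)c2ccccc2)C1=O | intermediate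
22 | (3R)-3-[(2R,3R,6S)-4-hydroxy-2,3-dimethyl-6-(3-methylbut-2-en-1-yl)-6-[(2R)-5-methyl-2-(2-methylprop-1-en-1-yl)hex-5-en-1-yl]-5,7-dioxo-3,5,6,7-tetrahydro-2H-chromen-8-yl]-3-phenylpropanoic acid | C=C(C)CC[C@@H](C=C(C)C)C[C@@]1(CC=C(C)C)C(=O)C2=C(O)[C@H](C)[C@@H](C)OC2=C([C@H](CC(=O)O)c2ccccc2)C1=O | target

**Step count and risks**

Total: 15 steps. Longest linear sequence: 13 steps (steps 1–7, then 10–15); steps 8 and 9 form the side branch.

Steps most likely to fail:

Step 12. The phenoxide may be alkylated at oxygen or at C8 instead of C6, and the facial bias of the acetal ring may be too small. The fallback replaces the bromide by a π-prenyl palladium electrophile (Tsuji–Trost). It sets out from 17: NaOMe (0.1 equiv) in MeOH at 0 °C followed by NH4Cl should give the free phenol methyl ester F1. F1 is then treated with Pd(PPh3)4 (zerovalent palladium, 5 mol %) and methyl 3-methylbut-2-en-1-yl carbonate in THF at room temperature. Under palladium catalysis O-allylation is reversible and C-allylation is not, so the material should collect as the C6 dienone. The bulky complex reacts through its unsubstituted terminus and should respond more strongly to the shape of the fused ring. The fallback comes back to the route at 19.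

Step 10. Loss of sulfinate from the hydrogen-bonded, acyl-conjugated phenoxide may be slow, so that self-condensation of 14 and base attack on the lactone outrun the alkylation. The fallback changes the leaving group to an ammonium group. It sets out from 10: Me2N=CH2 I (Eschenmoser's salt) in CH2Cl2 should give the C6 Mannich base F2, and MeI the trimethylammonium iodide F3. With 14, the same amine catalyst and NaHCO3 in CH2Cl2/H2O at room temperature, F3 should lose trimethylamine to give 15. The enamine addition and lactol closure then follow as in step 10, and the fallback comes back at 16.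

Step 11. The closed tautomer may be too scarce, so that silylation stalls and the free aldehyde epimerises at Cb or the phenol is silylated. The fallback closes the ring under thermodynamic drive instead of kinetic trapping. It sets out from 16: HC(OMe)3 (1.5 equiv) and camphorsulfonic acid (5 mol %) in CH2Cl2 should give the open dimethyl acetal F4. Over 4 Å sieves F4 loses methanol to the cyclic O5 methyl acetal F5; the small amount of methanol and the non-nucleophilic solvent spare the lactone. NaOMe/MeOH and prenyl bromide, as in step 12, then lead through the sodium phenoxide F6 to the prenylated dienone F7. Dilute HCl in THF/H2O hydrolyses the acetal of F7, the enol oxygen O5 being a good leaving group, and the fallback comes back at 20.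

**Further compounds**

F1 | step 12 | free phenol methyl ester from methanolysis of the lactone of 17 (silyl acetal intact) | C=C(C)CC[C@@H]4Cc1c(OC4O[Si](C)(C)C(C)(C)C)c2C(=O)[C@H](C)[C@@H](C)Oc2c([C@H](CC(=O)OC)c2ccccc2)c1O
F2 | step 10 | 6-(dimethylaminomethyl) analogue of 11 (Mannich base of 10) | CN(C)Cc1c(O)c2C(=O)[C@H](C)[C@@H](C)Oc2c2c1OC(=O)C[C@@H]2c1ccccc1
F3 | step 10 | 6-(trimethylammoniomethyl) iodide from F2 | C[N+](C)(C)Cc1c(O)c2C(=O)[C@H](C)[C@@H](C)Oc2c2c1OC(=O)C[C@@H]2c1ccccc1.[I-]
F4 | step 11 | dimethyl acetal of the open aldehyde form of 16 | C=C(C)CC[C@@H](C(OC)OC)Cc1c(O)c2C(=O)[C@H](C)[C@@H](C)Oc2c2c1OC(=O)C[C@@H]2c1ccccc1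
F5 | step 11 | cyclic O5 methyl acetal (methyl analogue of 17; anomeric carbon undefined) | C=C(C)CC[C@@H]4Cc1c(OC4OC)c2C(=O)[C@H](C)[C@@H](C)Oc2c2c1OC(=O)C[C@@H]2c1ccccc1
F6 | step 11 | sodium 7-phenoxide methyl ester from F5 (methyl acetal analogue of 18) | C=C(C)CC[C@@H]4Cc1c(OC4OC)c2C(=O)[C@H](C)[C@@H](C)Oc2c([C@H](CC(=O)OC)c2ccccc2)c1[O-].[Na+]
F7 | step 11 | 6-prenyl cyclohexa-2,4-dienone with O5 methyl acetal (methyl acetal analogue of 19) | C=C(C)CC[C@@H]4C[C@@]1(CC=C(C)C)C(OC4OC)=C2C(=O)[C@H](C)[C@@H](C)OC2=C([C@H](CC(=O)OC)c2ccccc2)C1=O
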